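**Retrosynthetic overview**

- Numbering: ring C1 (angelate), C2, C3 (methyl), C4 (hydroxyl), C5, C6 (side chain); chain C7 (methyl), C8, C9 (acetate), C10=C11.
- Feature: O1 and C9 are connected through C1–C6–C7–C8, so the run O1–C1–C6–C7–C8–C9 can exist as a six-membered lactone trans-fused to the cyclohexane. An acrylate on O1 supplies C8 and C9.
- Disconnections: C9–C10 (alkenyllithium opens the lactone and frees only O1); C7=C8 (ring-closing metathesis, then axial hydride delivery sets C7); C6–C7 (cuprate anti to the C1 silyloxy group); C3–CH3 (enone alpha' methylation); C1 from desymmetrization of a meso endoperoxide.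
- Rings: the carbocycle comes intact from cyclohexa-1,3-diene. The lactone is the only ring made (step 11) and is opened again in step 13.
- End game: angelate on O1, reagent-controlled reduction at C9, acetate, desilylation at C4.

Key step: step 11

Assumption: the two pseudoenantiomeric 6'-hydroxy-9-O-acetyl cinchona bases give opposite enantiomers of 3. The quinine-derived base is written in step 2 as the one giving (R)-3; if the sense proves opposite, the quinidine-derived base (9-O-acetylcupreidine) takes its place with no other change.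

**Route**

Step 1
Reactants: 1 cyclohexa-1,3-diene
Product: 2 (1R,4S)-2,3-dioxabicyclo[2.2.2]oct-5-ene (meso endoperoxide)
Conditions: O2, tetraphenylporphyrin (cat.), visible light, CH2Cl2, 0 °C
Reagents that add atoms: dioxygen, O=O
Why: Sensitized photooxygenation, in which singlet oxygen adds across the s-cis diene in a [4+2] cycloaddition, should give the meso bicyclic peroxide.

Step 2
Reactants: 2 meso endoperoxide
Product: 3 (4R)-4-hydroxycyclohex-2-en-1-one
Conditions: 9-O-acetylcupreine (10 mol %), CH2Cl2, rt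
Reagents that add atoms: none
Why: Kornblum–DeLaMare rearrangement under chiral base catalysis, in which the quinuclidine nitrogen removes one of the two enantiotopic bridgehead hydrogens with O–O cleavage, should desymmetrize the peroxide and set the C1 carbinol (target numbering) as R.

Step 3
Reactants: 3 (4R)-4-hydroxycyclohex-2-en-1-one
Product: 4 (4R)-4-(triethylsilyloxy)cyclohex-2-en-1-one
Conditions: Et3SiCl, imidazole, CH2Cl2, 0 °C
Reagents that add atoms: chlorotriethylsilane, CC[Si](Cl)(CC)CC
Why: Imidazole-mediated silylation of a secondary alcohol gives a triethylsilyl ether that will direct the cuprate anti and can later be removed beside a tert-butyldimethylsilyl ether.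

Step 4
Reactants: 4 (4R)-4-(triethylsilyloxy)cyclohex-2-en-1-one
Product: 6 (4R)-6-methyl-4-(triethylsilyloxy)cyclohex-2-en-1-one (both C6 epimers), via lithium dienolate 5 (not isolated)
Conditions: LiN(i-Pr)2, THF, −78 °C; MeI, −78 → −40 °C
Reagents that add atoms: iodomethane, CI
Why: Kinetic deprotonation of the enone at its only alpha' position gives the cross-conjugated dienolate, and SN2 methylation then places the methyl at C3 (target numbering) without regiochemical ambiguity, which is the reason for methylating before the conjugate addition; the new centre is corrected in step 6.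

Step 5
Reactants: 6 (4R)-6-methyl-4-(triethylsilyloxy)cyclohex-2-en-1-one; 7 isopropenylmagnesium bromide
Product: 9 (4R,5S)-2-methyl-5-(prop-1-en-2-yl)-4-(triethylsilyloxy)cyclohexan-1-one (both C2 epimers), via bromomagnesium diisopropenylcuprate 8 (not isolated)
Conditions: 7 (2.4 equiv), CuBr·SMe2 (1.2 equiv), THF, −78 → −40 °C; aq. NH4Cl
Reagents that add atoms: isopropenylmagnesium bromide 7, CC(=C)[Mg]Br
Why: Conjugate addition of the Gilman-type cuprate should occur on the enone face anti to the adjacent silyloxy group, the usual outcome for 4-silyloxycyclohex-2-enones, setting C6 (target numbering) as S with the isopropenyl group trans to O1.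

Step 6
Reactants: 9 ketone as C2 epimers
Product: 10 (2S,4R,5S)-2-methyl-5-(prop-1-en-2-yl)-4-(triethylsilyloxy)cyclohexan-1-one
Conditions: DBU (0.5 equiv), toluene, 40 °C
Reagents that add atoms: none
Why: Base-mediated epimerization through the enolate should place the methyl equatorial, cis to the equatorial C1 silyloxy group, in the chair that keeps the trans C1 and C6 substituents diequatorial, so thermodynamic control sets C3 (target numbering) as S.

Step 7
Reactants: 10 (2S,4R,5S)-ketone
Product: 11 (1R,2S,4R,5S)-2-methyl-5-(prop-1-en-2-yl)-4-(triethylsilyloxy)cyclohexan-1-ol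
Conditions: LiBH(s-Bu)3, THF, −78 °C; NaOH, H2O2, 0 °C
Reagents that add atoms: none
Why: Ketone reduction by the bulky trialkylborohydride follows steric approach control, with hydride entering along the equatorial direction of the locked chair, so the C4 hydroxyl (target numbering) should form axial and cis to the C3 methyl, as in the reduction of 2-methylcyclohexanone to the cis alcohol.

Step 8
Reactants: 11 axial alcohol
Product: 12 tert-butyldimethyl{[(1R,2S,4R,5S)-2-methyl-5-(prop-1-en-2-yl)-4-(triethylsilyloxy)cyclohexyl]oxy}silane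
Conditions: t-BuMe2SiOTf, 2,6-lutidine, CH2Cl2, −78 → 0 °C
Reagents that add atoms: tert-butyldimethylsilyl trifluoromethanesulfonate, CC(C)(C)[Si](C)(C)OS(=O)(=O)C(F)(F)F
Why: Silylation with the silyl triflate and a hindered pyridine base should protect even the hindered axial secondary alcohol as a robust silyl ether.

Step 9
Reactants: 12 bis-silyl ether
Product: 13 (1R,2S,4R,5S)-4-[(tert-butyldimethylsilyl)oxy]-5-methyl-2-(prop-1-en-2-yl)cyclohexan-1-ol
Conditions: PPTS (cat.), MeOH/CH2Cl2, 0 °C
Reagents that add atoms: none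
Why: Selective acid-catalysed methanolysis should cleave the more acid-labile, less hindered triethylsilyl ether at C1 and leave the hindered axial tert-butyldimethylsilyl ether at C4.

Step 10
Reactants: 13 C1 alcohol; 14 acryloyl chloride
Product: 15 (1R,2S,4R,5S)-4-[(tert-butyldimethylsilyl)oxy]-5-methyl-2-(prop-1-en-2-yl)cyclohexyl prop-2-enoate
Conditions: 14, i-Pr2NEt, CH2Cl2, −40 → 0 °C
Reagents that add atoms: acryloyl chloride 14, C=CC(=O)Cl
Why: Esterification of the equatorial secondary alcohol with the acid chloride and a tertiary amine installs the acrylate that carries C8 and C9.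

Step 11
Reactants: 15 acrylate
Product: 16 (4aS,6R,7S,8aR)-6-[(tert-butyldimethylsilyl)oxy]-4,7-dimethyl-4a,5,6,7,8,8a-hexahydro-2H-chromen-2-one
Conditions: second-generation Grubbs catalyst RuCl2(PCy3)(H2IMes)(=CHPh) (10 mol %), toluene (0.005 M), 80 °C, argon sparge
Reagents that add atoms: none
Why: The ruthenium alkylidene exchanges with one terminal alkene of 15 by [2+2] cycloaddition and retro-[2+2] through a ruthenacyclobutane, and the substrate-bound alkylidene then closes on the second alkene in the same way, releasing ethene. The closest known reaction type is ring-closing metathesis of acrylates of homoallylic alcohols bearing a 1,1-disubstituted alkene, which gives 4-methyl-5,6-dihydro-2H-pyran-2-ones. The one ring closed is the six-membered lactone O1–C1–C6–C7=C8–C9, joined between the two =CH2 termini, with an endocyclic trisubstituted C7=C8 bond whose geometry the ring imposes, trans-fused to the cyclohexane. No stereocentre is formed. The step needs ring closure to win over intermolecular cross-metathesis of the acrylate; this should be secured by the absence of any other alkene, by the gauche arrangement of the trans-diequatorial C1 acrylate and C6 isopropenyl group, and by high dilution.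

Step 12
Reactants: 16 unsaturated lactone
Product: 17 (4R,4aS,6R,7S,8aR)-6-[(tert-butyldimethylsilyl)oxy]-4,7-dimethyloctahydro-2H-chromen-2-one
Conditions: [(PPh3)CuH]6 (0.5 equiv), H2O (5 equiv), toluene/THF, rt
Reagents that add atoms: none
Why: Copper hydride conjugate reduction of the unsaturated lactone should deliver hydride to C7 along the axial trajectory of the locked trans-fused half-chair, anti to the axial C6–H, so that the C7 methyl becomes equatorial (C7 R), the copper enolate being protonated by the added water.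

Step 13
Reactants: 17 saturated lactone; 18 1-bromo-2-methylprop-1-ene
Product: 21 (6R)-6-[(1S,2R,4S,5R)-5-[(tert-butyldimethylsilyl)oxy]-2-hydroxy-4-methylcyclohexyl]-2-methylhept-2-en-4-one, via 2-methylprop-1-enyllithium 19 (not isolated), via lithium lactol alkoxide 20 (not isolated)
Conditions: 18, t-BuLi (2 equiv), Et2O, −78 °C; then 17 (19 at 1.2 equiv), THF, −78 °C; aq. NH4Cl at −78 °C
Reagents that add atoms: 1-bromo-2-methylprop-1-ene 18, CC(C)=CBr
Why: Bromine–lithium exchange gives the alkenyllithium, which should add once to the lactone carbonyl (acyl substitution of a lactone by an organolithium) to form a lactol alkoxide that persists until the cold quench, so that C9 becomes the enone carbonyl and only the C1 hydroxyl is freed; conjugation should favour the open hydroxy enone over its lactol.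

Step 14
Reactants: 21 hydroxy enone; 22 angelic acid ((2Z)-2-methylbut-2-enoic acid)
Product: 24 (1R,2S,4R,5S)-4-[(tert-butyldimethylsilyl)oxy]-5-methyl-2-[(2R)-6-methyl-4-oxohept-5-en-2-yl]cyclohexyl (2Z)-2-methylbut-2-enoate, via angelic 2,4,6-trichlorobenzoic anhydride 23 (not isolated)
Conditions: 22, 2,4,6-Cl3C6H2COCl, Et3N, toluene, rt; then 21, 80 °C
Reagents that add atoms: angelic acid 22, C/C=C(/C)C(=O)O
Why: Yamaguchi-type esterification through the mixed anhydride, run without a nucleophilic catalyst, is the established way to acylate a secondary alcohol with angelic acid without Z-to-E isomerization to the tiglate.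

Step 15
Reactants: 24 angelate enone
Product: 25 (1R,2S,4R,5S)-4-[(tert-butyldimethylsilyl)oxy]-2-[(2R,4R)-4-hydroxy-6-methylhept-5-en-2-yl]-5-methylcyclohexyl (2Z)-2-methylbut-2-enoate
Conditions: (S)-Me-CBS oxazaborolidine [(S)-1-methyl-3,3-diphenyltetrahydro-1H,3H-pyrrolo[1,2-c][1,3,2]oxazaborole] (1 equiv), catecholborane, toluene, −78 °C
Reagents that add atoms: none
Why: Corey–Bakshi–Shibata reduction, in which the ketone binds the catalyst boron anti to the larger 2-methylprop-1-enyl group and hydride comes from the coordinated borane, should give the (9R) allylic alcohol with the (S)-catalyst by reagent control, while catecholborane at −78 °C leaves the angelate and the alkenes untouched.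

Step 16
Reactants: 25 allylic alcohol
Product: 26 (1R,2S,4R,5S)-2-[(2R,4R)-4-acetoxy-6-methylhept-5-en-2-yl]-4-[(tert-butyldimethylsilyl)oxy]-5-methylcyclohexyl (2Z)-2-methylbut-2-enoate
Conditions: Ac2O, pyridine, DMAP (cat.), CH2Cl2, 0 °C → rt
Reagents that add atoms: acetic anhydride, CC(=O)OC(C)=O
Why: Acetylation of the secondary allylic alcohol with the anhydride under nucleophilic catalysis proceeds at oxygen with retention at C9.

Step 17
Reactants: 26 silyl-protected diester
Product: 27 CNP0237033.1, (1R,2S,4R,5S)-2-[(2R,4R)-4-acetoxy-6-methylhept-5-en-2-yl]-4-hydroxy-5-methylcyclohexyl (2Z)-2-methylbut-2-enoate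
Conditions: HF·pyridine, pyridine, THF, 0 °C → rt
Reagents that add atoms: none
Why: Fluoride-mediated desilylation with pyridine-buffered HF·pyridine should free the axial C4 hydroxyl while both esters, the angelate geometry and the allylic acetate survive the mildly acidic medium.

**Compound list**

1 | cyclohexa-1,3-diene | C1=CC=CCC1 | starting material
2 | (1R,4S)-2,3-dioxabicyclo[2.2.2]oct-5-ene | O1O[C@H]2CC[C@@H]1C=C2 | intermediate
3 | (4R)-4-hydroxycyclohex-2-en-1-one | O[C@@H]1CCC(=O)C=C1 | intermediate
4 | (4R)-4-(triethylsilyloxy)cyclohex-2-en-1-one | CC[Si](CC)(CC)O[C@@H]1CCC(=O)C=C1 | intermediate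
5 | lithium (4R)-4-(triethylsilyloxy)cyclohexa-1,5-dien-1-olate | [Li]OC1=CC[C@@H](O[Si](CC)(CC)CC)C=C1 | intermediate
6 | (4R)-6-methyl-4-(triethylsilyloxy)cyclohex-2-en-1-one, C6 epimers | CC[Si](CC)(CC)O[C@@H]1CC(C)C(=O)C=C1 | intermediate
7 | isopropenylmagnesium bromide | CC(=C)[Mg]Br | starting material
8 | bromomagnesium di(prop-1-en-2-yl)cuprate | CC(=C)[Cu-]C(C)=C.[Mg+]Br | intermediate
9 | (4R,5S)-2-methyl-5-(prop-1-en-2-yl)-4-(triethylsilyloxy)cyclohexan-1-one, C2 epimers | CC[Si](CC)(CC)O[C@@H]1CC(C)C(=O)C[C@H]1C(C)=C | intermediate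
10 | (2S,4R,5S)-2-methyl-5-(prop-1-en-2-yl)-4-(triethylsilyloxy)cyclohexan-1-one | CC[Si](CC)(CC)O[C@@H]1C[C@H](C)C(=O)C[C@H]1C(C)=C | intermediate
11 | (1R,2S,4R,5S)-2-methyl-5-(prop-1-en-2-yl)-4-(triethylsilyloxy)cyclohexan-1-ol | CC[Si](CC)(CC)O[C@@H]1C[C@H](C)[C@H](O)C[C@H]1C(C)=C | intermediate
12 | tert-butyldimethyl{[(1R,2S,4R,5S)-2-methyl-5-(prop-1-en-2-yl)-4-(triethylsilyloxy)cyclohexyl]oxy}silane | CC[Si](CC)(CC)O[C@@H]1C[C@H](C)[C@H](O[Si](C)(C)C(C)(C)C)C[C@H]1C(C)=C | intermediate
13 | (1R,2S,4R,5S)-4-[(tert-butyldimethylsilyl)oxy]-5-methyl-2-(prop-1-en-2-yl)cyclohexan-1-ol | O[C@@H]1C[C@H](C)[C@H](O[Si](C)(C)C(C)(C)C)C[C@H]1C(C)=C | intermediate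
14 | acryloyl chloride | C=CC(=O)Cl | starting material
15 | (1R,2S,4R,5S)-4-[(tert-butyldimethylsilyl)oxy]-5-methyl-2-(prop-1-en-2-yl)cyclohexyl prop-2-enoate | C=CC(=O)O[C@@H]1C[C@H](C)[C@H](O[Si](C)(C)C(C)(C)C)C[C@H]1C(C)=C | intermediate
16 | (4aS,6R,7S,8aR)-6-[(tert-butyldimethylsilyl)oxy]-4,7-dimethyl-4a,5,6,7,8,8a-hexahydro-2H-chromen-2-one | O2[C@@H]1C[C@H](C)[C@H](O[Si](C)(C)C(C)(C)C)C[C@H]1C(C)=CC2=O | intermediate
17 | (4R,4aS,6R,7S,8aR)-6-[(tert-butyldimethylsilyl)oxy]-4,7-dimethyloctahydro-2H-chromen-2-one | O2[C@@H]1C[C@H](C)[C@H](O[Si](C)(C)C(C)(C)C)C[C@H]1[C@H](C)CC2=O | intermediate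
18 | 1-bromo-2-methylprop-1-ene | CC(C)=CBr | starting material
19 | 2-methylprop-1-enyllithium | [Li]C=C(C)C | intermediate
20 | lithium (4R,4aS,6R,7S,8aR)-6-[(tert-butyldimethylsilyl)oxy]-4,7-dimethyl-2-(2-methylprop-1-en-1-yl)octahydro-2H-chromen-2-olate, C2 epimers | O2[C@@H]1C[C@H](C)[C@H](O[Si](C)(C)C(C)(C)C)C[C@H]1[C@H](C)CC2(O[Li])C=C(C)C | intermediate
21 | (6R)-6-[(1S,2R,4S,5R)-5-[(tert-butyldimethylsilyl)oxy]-2-hydroxy-4-methylcyclohexyl]-2-methylhept-2-en-4-one | O[C@@H]1C[C@H](C)[C@H](O[Si](C)(C)C(C)(C)C)C[C@H]1[C@H](C)CC(=O)C=C(C)C | intermediate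
22 | angelic acid, (2Z)-2-methylbut-2-enoic acid | C/C=C(/C)C(=O)O | starting material
23 | (2Z)-2-methylbut-2-enoic 2,4,6-trichlorobenzoic anhydride | C/C=C(/C)C(=O)OC(=O)c1c(Cl)cc(Cl)cc1Cl | intermediate
24 | (1R,2S,4R,5S)-4-[(tert-butyldimethylsilyl)oxy]-5-methyl-2-[(2R)-6-methyl-4-oxohept-5-en-2-yl]cyclohexyl (2Z)-2-methylbut-2-enoate | C/C=C(/C)C(=O)O[C@@H]1C[C@H](C)[C@H](O[Si](C)(C)C(C)(C)C)C[C@H]1[C@H](C)CC(=O)C=C(C)C | intermediate
25 | (1R,2S,4R,5S)-4-[(tert-butyldimethylsilyl)oxy]-2-[(2R,4R)-4-hydroxy-6-methylhept-5-en-2-yl]-5-methylcyclohexyl (2Z)-2-methylbut-2-enoate | C/C=C(/C)C(=O)O[C@@H]1C[C@H](C)[C@H](O[Si](C)(C)C(C)(C)C)C[C@H]1[C@H](C)C[C@H](C=C(C)C)O | intermediate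
26 | (1R,2S,4R,5S)-2-[(2R,4R)-4-acetoxy-6-methylhept-5-en-2-yl]-4-[(tert-butyldimethylsilyl)oxy]-5-methylcyclohexyl (2Z)-2-methylbut-2-enoate | C/C=C(/C)C(=O)O[C@@H]1C[C@H](C)[C@H](O[Si](C)(C)C(C)(C)C)C[C@H]1[C@H](C)C[C@H](C=C(C)C)OC(C)=O | intermediate
27 | CNP0237033.1, (1R,2S,4R,5S)-2-[(2R,4R)-4-acetoxy-6-methylhept-5-en-2-yl]-4-hydroxy-5-methylcyclohexyl (2Z)-2-methylbut-2-enoate | C/C=C(/C)C(=O)O[C@@H]1C[C@H](C)[C@H](O)C[C@H]1[C@H](C)C[C@H](C=C(C)C)OC(C)=O | target

**Step count**

Total steps: 17. Longest linear sequence: 17 steps (1 → 27); all other components are commercial.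

**Steps most likely to fail**

Step 11 (ring-closing metathesis). Initiation at the hindered 1,1-disubstituted alkene may be slow, so that intermolecular cross-metathesis of the acrylate and thermal decay of the catalyst compete with closure. The fallback sets out from alcohol 13 and returns at lactone 16, forming the same C7=C8 bond by olefination instead of metathesis.
- Alcohol 13 is esterified with diethylphosphonoacetic acid (DCC, DMAP cat., CH2Cl2) to (1R,2S,4R,5S)-4-[(tert-butyldimethylsilyl)oxy]-5-methyl-2-(prop-1-en-2-yl)cyclohexyl 2-(diethoxyphosphoryl)acetate F1.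
- Ozonolysis (O3, CH2Cl2/MeOH, −78 °C; Me2S) converts the isopropenyl group into the methyl ketone, (1R,2R,4R,5S)-2-acetyl-4-[(tert-butyldimethylsilyl)oxy]-5-methylcyclohexyl 2-(diethoxyphosphoryl)acetate F2.
- Intramolecular Horner–Wadsworth–Emmons olefination under Masamune–Roush conditions (LiCl, i-Pr2NEt, MeCN) closes the unsaturated lactone 16.

Step 13 (lactone opening). The tetrahedral adduct may collapse in the flask and the released enone may take up a second equivalent of alkenyllithium, or the lactone may simply be enolized. The fallback sets out from lactone 17 and returns at hydroxy enone 21.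
- AlMe3-mediated aminolysis with MeNH(OMe)·HCl (CH2Cl2, 0 °C) opens the lactone to the hydroxy Weinreb amide, (3R)-3-[(1S,2R,4S,5R)-5-[(tert-butyldimethylsilyl)oxy]-2-hydroxy-4-methylcyclohexyl]-N-methoxy-N-methylbutanamide F3.
- Excess alkenyllithium 19 (3 equiv, THF, −78 °C) first deprotonates the hydroxyl and then adds once, giving a chelated adduct that releases 21 only on work-up.

Step 15 (reduction at C9). Facial discrimination may be insufficient, because the catalyst must tell the 2-methylprop-1-enyl group from a beta-branched alkyl group with no help from the distant ring stereocentres. The fallback sets out from enone 24 and returns at alcohol 25 and acetate 26.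
- Luche reduction (NaBH4, CeCl3·7H2O, MeOH, −78 °C) gives both C9 alcohols, which are separated by chromatography.
- The (9R) alcohol is 25 and continues with step 16.
- The (9S) alcohol, (1R,2S,4R,5S)-4-[(tert-butyldimethylsilyl)oxy]-2-[(2R,4S)-4-hydroxy-6-methylhept-5-en-2-yl]-5-methylcyclohexyl (2Z)-2-methylbut-2-enoate F4, is converted with inversion into acetate 26 by Mitsunobu reaction with acetic acid (PPh3, DIAD, toluene, 0 °C), so both epimers converge on 26.

**Further compounds**

F1 | step 11 | (1R,2S,4R,5S)-4-[(tert-butyldimethylsilyl)oxy]-5-methyl-2-(prop-1-en-2-yl)cyclohexyl 2-(diethoxyphosphoryl)acetate | CCOP(=O)(OCC)CC(=O)O[C@@H]1C[C@H](C)[C@H](O[Si](C)(C)C(C)(C)C)C[C@H]1C(C)=C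
F2 | step 11 | (1R,2R,4R,5S)-2-acetyl-4-[(tert-butyldimethylsilyl)oxy]-5-methylcyclohexyl 2-(diethoxyphosphoryl)acetate | CCOP(=O)(OCC)CC(=O)O[C@@H]1C[C@H](C)[C@H](O[Si](C)(C)C(C)(C)C)C[C@H]1C(C)=O
F3 | step 13 | (3R)-3-[(1S,2R,4S,5R)-5-[(tert-butyldimethylsilyl)oxy]-2-hydroxy-4-methylcyclohexyl]-N-methoxy-N-methylbutanamide | O[C@@H]1C[C@H](C)[C@H](O[Si](C)(C)C(C)(C)C)C[C@H]1[C@H](C)CC(=O)N(C)OC
F4 | step 15 | (1R,2S,4R,5S)-4-[(tert-butyldimethylsilyl)oxy]-2-[(2R,4S)-4-hydroxy-6-methylhept-5-en-2-yl]-5-methylcyclohexyl (2Z)-2-methylbut-2-enoate | C/C=C(/C)C(=O)O[C@@H]1C[C@H](C)[C@H](O[Si](C)(C)C(C)(C)C)C[C@H]1[C@H](C)C[C@@H](C=C(C)C)O
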